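The earlier runs and the new flask come from a simulation on assumed constants; scatter was added.

- Watch the rate.

| flask | E | L | remark | time |
|---|---|---|---|---|
| Tuesday's | 0.011 M | 0.011 M | run made earlier |  |
| Friday's | 0.0055 M | 0.011 M | run made earlier |  |
| Saturday's | 0.0083 M | 0.011 M | run made earlier |  |
| Wednesday's | 0.011 M | 0.0055 M | run made earlier |  |
| midnight | 0.011 M (fed, over 1.5 min) | 0.0110 M | all else is in the flask from the start; the feed brings no volume worth counting | 2.0 min |
| autumn | 0.011 M | 0.0110 M (fed, over 1.5 min) | all else is in the flask from the start; the feed brings no volume worth counting | 2.0 min |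
| spring | 0.011 M | 0.0110 M (in portions, 2, over 1.5 min) | first portion at the start, last at 1.5 min | 2.0 min |
| winter | 0.011 M | 0.0110 M | everything together at the start | 2.0 min |

| run | time / s | G / % | Q / % |
|---|---|---|---|
| Tuesday's | 10.0 | 18.1 | 0.5 |
| Tuesday's | 15.0 | 24.5 | 0.3 |
| Tuesday's | 20.0 | 30.8 | 0 |
| Tuesday's | 30.0 | 43.9 | 0.9 |
| Tuesday's | 50.0 | 60.7 | 0.3 |
| Tuesday's | 80.0 | 78.5 | 0.3 |
| Tuesday's | 120 | 90.2 | 0.1 |
| Friday's | 10.0 | 17.7 | 0.4 |
| Friday's | 12.0 | 20.4 | 0 |
| Friday's | 20.0 | 31.8 | 0.2 |
| Friday's | 25.0 | 37.7 | 0.3 |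
| Friday's | 40.0 | 53.6 | 0.1 |
| Friday's | 60.0 | 67.8 | 0 |
| Friday's | 90.0 | 81.6 | 0.2 |
| Saturday's | 10.0 | 17.6 | 1.1 |
| Saturday's | 15.0 | 25.6 | 0.3 |
| Saturday's | 25.0 | 37.0 | 0 |
| Saturday's | 40.0 | 52.6 | 0.3 |
| Saturday's | 60.0 | 67.7 | 0.2 |
| Saturday's | 80.0 | 77.7 | 0.3 |
| Saturday's | 90.0 | 81.8 | 0 |
| Wednesday's | 20.0 | 31.2 | 0 |
| Wednesday's | 40.0 | 50.5 | 0 |
| Wednesday's | 60.0 | 49.9 | 0 |
| Wednesday's | 80.0 | 49.2 | 0.1 |
| Wednesday's | 90.0 | 48.9 | 0.1 |

(scatter of a reading: 0.5 percentage points)



1. which flask leads in amount of G, in percent of the E charged ("all alike" within 1.5 percentage points) (midnight / autumn / spring / winter / all alike)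
2. how much G is there at the end, in percent of the E charged: midnight
3. how much G is there at the end, in percent of the E charged: autumn
4. how much G is there at the end, in percent of the E charged: spring
5. how much G is there at the end, in percent of the E charged: winter

- Tuesday's last reading has G at 90.2% after 120 s, so you can read the pace straight off: E is used at 0.0194 s⁻¹ of what is present, and the rate of G drops by one power of ten in 119 s. Call that span, counted only while E and L are together, the decade time.
- The amounts do not shift this pace. At 20.0 s Tuesday's reads 30.8%, Friday's, with half the E, reads 31.8%, and Wednesday's, with half the L, reads 31.2%. Friday's last reading gives a decade time of 122 s.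
- The falling E slows the rate smoothly: winter spends 1.01 decade times with E and L together, so its final rate is about one power of ten below its starting rate.
- The second brake is abrupt. In Wednesday's, L is the limiting reagent, and G reads 50.5% at 40.0 s and 48.9% at 90.0 s, so G has stopped rising. E was not read there, so this is my bet: the clock stops while L is absent.
- In spring, the first portion then lasts until the rate has halved, 35.8 s, and the last portion adds 30.0 s. Spring's clock reads 65.8 s, less than winter's 120 s, so I reckon G at 72.0% in spring.
- The forecast gives 72.9% for midnight, 89.3% for autumn, 87.5% for spring and 90% for winter, with winter ahead. On spring it stands 16 percentage points above my figure: it takes something made from E to wait for L, and calls that an inference, noting “no run re-adds L”.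
- The flasks give 72.7% for midnight, 87.5% for autumn, 73.0% for spring and 89.6% for winter, with winter ahead.

    E ⇌ X (K = 0.0220, k = 0.0190 s⁻¹)
    X ⇌ J (K = 1.30, k = 150 s⁻¹)
    L + X ⇌ Q (K = 29.0 L mol⁻¹, k = 1.30 × 10⁵ L mol⁻¹ s⁻¹)
    L + J → G (k = 1.70 × 10⁵ L mol⁻¹ s⁻¹)

- In spring, L reads 0% with E at 47.6% at 1.00 min, and L reads 0% with E at 47.6% at 1.50 min. E and X relax both ways with a half-life of 0.785 s in midnight, far shorter than the 0.61 min forward half-life of E in winter. From there the decade time gives spring 26.6% of E at the end, and the flask holds 27.0%. Midnight, carried on from 27% of E for another 1.00 min, reckons to 8.55%, and at 3.0 min it holds 8.8%.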